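**Retrosynthetic overview**
1. Marchantin C ⇐ BBr3 cleavage of its di-O-methyl ether ⇐ hydrogenation of a macrocyclic stilbene.
2. The 18-membered macrocycle is the only ring formed and is closed last, by intramolecular McMurry coupling of an open-chain dialdehyde (ring B–ring C bridge).
3. Dialdehyde ⇐ dinitrile (iBu2AlH). Its ring D–ring A two-carbon bridge ⇐ key intermolecular Perkin-type aldol condensation of a ring C/D arylacetic acid with a ring A/B benzaldehyde, then decarboxylation and C=C reduction.
4. Both halves ⇐ SNAr diaryl ether syntheses: isovanillin + 4-fluorobenzonitrile (rings A/B); 3-hydroxyphenylacetic acid + 2-fluoro-3-methoxybenzonitrile (rings C/D).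
5. All four benzene rings are bought.

Assumption: the target has no stereocentre or other stable stereogenic element (marchantin C is achiral), so there is no enantiocontrol to exercise; alkene geometries of intermediates are given but are erased by reduction.

Ring labels: ring A = 4-oxygenated, 3-aryloxy ring; ring B = para-phenylene; ring C = 1,2,3-trisubstituted ring (bridge carbon, aryloxy, oxygen); ring D = meta-phenylene.

**Step 1**
Reactants: 1 isovanillin (3-hydroxy-4-methoxybenzaldehyde); 2 4-fluorobenzonitrile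
Product: 3 4-(5-formyl-2-methoxyphenoxy)benzonitrile
Conditions: K2CO3, DMF, 110 °C
Reagents that add atoms: none
Why: SNAr, in which the phenoxide of 1 displaces the fluoride para to the nitrile of 2 through a nitrile-stabilised Meisenheimer adduct while the aldehyde is inert to K2CO3; no stereocentre is formed.

**Step 2**
Reactants: 4 3-hydroxyphenylacetic acid; 5 2-fluoro-3-methoxybenzonitrile
Product: 6 2-[3-(2-cyano-6-methoxyphenoxy)phenyl]acetic acid
Conditions: K2CO3 (3 equiv), DMSO, 120 °C; then HCl (aq)
Reagents that add atoms: none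
Why: SNAr, in which the phenoxide of doubly deprotonated 4 displaces the fluoride activated by the ortho nitrile of 5, the carboxylate (unlike an ester) offering no acidic CH for side reactions; no stereocentre is formed.

**Step 3**
Reactants: 6 2-[3-(2-cyano-6-methoxyphenoxy)phenyl]acetic acid; 3 4-(5-formyl-2-methoxyphenoxy)benzonitrile
Product: 8 (E)-2-[3-(2-cyano-6-methoxyphenoxy)phenyl]-3-[3-(4-cyanophenoxy)-4-methoxyphenyl]prop-2-enoic acid, via mixed acetic arylacetic anhydride 7 (not isolated)
Conditions: Ac2O, Et3N, 120 °C; then H2O, HCl (aq)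
Reagents that add atoms: acetic anhydride, CC(=O)OC(C)=O (its acetyl group is in 7 only and is lost again as acetic acid; 8 keeps no atom of it)
Why: Perkin condensation, an intermolecular aldol condensation in which Et3N enolises 7 at its doubly activated benzylic CH2, the enolate adds to the non-enolisable aldehyde 3, and acetylation with E1cB elimination gives the conjugated acid with the two aryl groups cis (E), a geometry that is erased later.

**Step 4**
Reactants: 8 (E)-2-[3-(2-cyano-6-methoxyphenoxy)phenyl]-3-[3-(4-cyanophenoxy)-4-methoxyphenyl]prop-2-enoic acid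
Product: 9 2-[3-[(Z)-2-[3-(4-cyanophenoxy)-4-methoxyphenyl]ethenyl]phenoxy]-3-methoxybenzonitrile
Conditions: Cu powder, quinoline, 210 °C
Reagents that add atoms: none
Why: copper-mediated protodecarboxylation of an alpha-arylcinnamic acid, in which the vinylcopper species is protonated with retention to give the (Z)-stilbene while aryl nitriles and aryl ethers tolerate the heat.

**Step 5**
Reactants: 9 2-[3-[(Z)-2-[3-(4-cyanophenoxy)-4-methoxyphenyl]ethenyl]phenoxy]-3-methoxybenzonitrile
Product: 10 2-[3-[2-[3-(4-cyanophenoxy)-4-methoxyphenyl]ethyl]phenoxy]-3-methoxybenzonitrile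
Conditions: TsNHNH2 (excess), NaOAc, DME–H2O, reflux
Reagents that add atoms: none
Why: diimide reduction, in which HN=NH generated from TsNHNH2 transfers H2 in a concerted syn fashion to the non-polar C=C only and leaves both aryl nitriles untouched.

**Step 6**
Reactants: 10 2-[3-[2-[3-(4-cyanophenoxy)-4-methoxyphenyl]ethyl]phenoxy]-3-methoxybenzonitrile
Product: 12 2-[3-[2-[3-(4-formylphenoxy)-4-methoxyphenyl]ethyl]phenoxy]-3-methoxybenzaldehyde, via bis(N-diisobutylaluminio)aldimine 11 (not isolated)
Conditions: iBu2AlH (3 equiv), CH2Cl2, −78 to 0 °C; then HCl (aq, 1 M), rt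
Reagents that add atoms: water, O (supplies the two aldehyde oxygens of 12); diisobutylaluminium hydride, CC(C)C[AlH]CC(C)C (its iBu2Al groups are in 11 only)
Why: partial reduction of nitriles with iBu2AlH, in which one hydride adds to each C≡N to give an N-aluminio imine that resists a second hydride at low temperature and is hydrolysed to the aldehyde on acidic work-up.

**Step 7**
Reactants: 12 2-[3-[2-[3-(4-formylphenoxy)-4-methoxyphenyl]ethyl]phenoxy]-3-methoxybenzaldehyde
Product: 13 macrocyclic (E)-stilbene: di-O-methyl marchantin C carrying CH=CH in place of the CH2CH2 bridge between ring B and ring C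
Conditions: TiCl4, Zn, pyridine, THF, reflux; 12 added slowly by syringe pump (high dilution)
Reagents that add atoms: none
Why: intramolecular McMurry coupling, in which low-valent titanium couples the two aryl aldehydes reductively and deoxygenates to the stilbene, slow addition favouring 18-membered ring closure over oligomerisation; the E isomer is expected, any Z isomer is carried along, and step 8 erases the geometry.

**Step 8**
Reactants: 13 macrocyclic (E)-stilbene
Product: 14 marchantin C di-O-methyl ether (ring A: 1-OMe, 2-O–ring B, 4-CH2CH2–ring D; ring B para; ring C: 1-CH2CH2–ring B, 2-O–ring D, 3-OMe; ring D meta)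
Conditions: H2 (1 atm), 10% Pd/C, EtOAc, rt
Reagents that add atoms: none
Why: heterogeneous catalytic hydrogenation of the stilbene C=C, with aryl methyl ethers and diaryl ethers inert at 1 atm and no benzylic heteroatom present to be hydrogenolysed.

**Step 9**
Reactants: 14 marchantin C di-O-methyl ether
Product: 16 marchantin C, via bis(dibromoboryl) ether 15 (not isolated)
Conditions: BBr3 (excess), CH2Cl2, −78 °C to rt; then H2O
Reagents that add atoms: boron tribromide, BrB(Br)Br (its BBr2 groups are in 15 only; 16 keeps no atom of it)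
Why: BBr3 ether cleavage, in which the Lewis acid complexes each methoxy oxygen and bromide attacks the methyl group by SN2, so only the methyl ethers are cleaved (diaryl ethers cannot react this way) and hydrolysis of the aryl borates frees both phenols.

**Compound list**
1 | isovanillin (3-hydroxy-4-methoxybenzaldehyde) | COc1ccc(C=O)cc1O | starting material
2 | 4-fluorobenzonitrile | N#Cc1ccc(F)cc1 | starting material
3 | 4-(5-formyl-2-methoxyphenoxy)benzonitrile | COc1ccc(C=O)cc1Oc1ccc(C#N)cc1 | intermediate
4 | 3-hydroxyphenylacetic acid | OC(=O)Cc1cccc(O)c1 | starting material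
5 | 2-fluoro-3-methoxybenzonitrile | COc1cccc(C#N)c1F | starting material
6 | 2-[3-(2-cyano-6-methoxyphenoxy)phenyl]acetic acid | COc1cccc(C#N)c1Oc1cccc(CC(=O)O)c1 | intermediate
7 | acetic 2-[3-(2-cyano-6-methoxyphenoxy)phenyl]acetic anhydride | COc1cccc(C#N)c1Oc1cccc(CC(=O)OC(C)=O)c1 | intermediate (not isolated)
8 | (E)-2-[3-(2-cyano-6-methoxyphenoxy)phenyl]-3-[3-(4-cyanophenoxy)-4-methoxyphenyl]prop-2-enoic acid | OC(=O)/C(c1cccc(Oc2c(OC)cccc2C#N)c1)=C/c1ccc(OC)c(Oc2ccc(C#N)cc2)c1 | intermediate
9 | 2-[3-[(Z)-2-[3-(4-cyanophenoxy)-4-methoxyphenyl]ethenyl]phenoxy]-3-methoxybenzonitrile | N#Cc1cccc(OC)c1Oc1cccc(/C=C\c2ccc(OC)c(Oc3ccc(C#N)cc3)c2)c1 | intermediate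
10 | 2-[3-[2-[3-(4-cyanophenoxy)-4-methoxyphenyl]ethyl]phenoxy]-3-methoxybenzonitrile | N#Cc1cccc(OC)c1Oc1cccc(CCc2ccc(OC)c(Oc3ccc(C#N)cc3)c2)c1 | intermediate
11 | bis(N-diisobutylaluminio)aldimine of 12 (imine geometry not defined) | CC(C)C[Al](CC(C)C)N=Cc1cccc(OC)c1Oc1cccc(CCc2ccc(OC)c(Oc3ccc(C=N[Al](CC(C)C)CC(C)C)cc3)c2)c1 | intermediate (not isolated)
12 | 2-[3-[2-[3-(4-formylphenoxy)-4-methoxyphenyl]ethyl]phenoxy]-3-methoxybenzaldehyde | O=Cc1cccc(OC)c1Oc1cccc(CCc2ccc(OC)c(Oc3ccc(C=O)cc3)c2)c1 | intermediate
13 | macrocyclic (E)-stilbene (di-O-methyl marchantin C with CH=CH between ring B and ring C) | COc1ccc2cc1Oc1ccc(cc1)/C=C/c1cccc(OC)c1Oc1cccc(c1)CC2 | intermediate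
14 | marchantin C di-O-methyl ether | COc1ccc2cc1Oc1ccc(cc1)CCc1cccc(OC)c1Oc1cccc(c1)CC2 | intermediate
15 | marchantin C bis(O-dibromoboryl) ether | BrB(Br)Oc1ccc2cc1Oc1ccc(cc1)CCc1cccc(OB(Br)Br)c1Oc1cccc(c1)CC2 | intermediate (not isolated)
16 | marchantin C | Oc1ccc2cc1Oc1ccc(cc1)CCc1cccc(O)c1Oc1cccc(c1)CC2 | target

**Totals**
Total step count: 9.
Longest linear sequence: 8 steps (1 → 3 → 8 → 9 → 10 → 12 → 13 → 14 → 16, equally long from 4).

**Three steps most likely to fail, with fallbacks**

Step 2 (SNAr on the hindered fluoride 5, activated only by one nitrile). The fallback sets out from 4 and uses the more strongly activated 2-fluoro-3-methoxybenzaldehyde (bought; COc1cccc(C=O)c1F) under K2CO3, DMSO, 90 °C, then HCl, to give 2-[3-(2-formyl-6-methoxyphenoxy)phenyl]acetic acid F1. Heating this with NH2OH·HCl and HCO2Na in HCO2H forms the oxime 2-[3-[2-[(E)-(hydroxyimino)methyl]-6-methoxyphenoxy]phenyl]acetic acid F2 in the flask and dehydrates it to the nitrile. This comes back to the route at 6.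

Step 4 (decarboxylation at 210 °C in Cu/quinoline). The fallback sets out from 8 and replaces the thermal, copper-mediated process on the unsaturated acid by a radical decarboxylation on the saturated acid. The conjugated C=C, too hindered for diimide, is hydrogenated with H2 (1 atm), 5% Pd/C, EtOAc, rt, stopped after one equivalent (aryl nitriles react only slowly under these conditions), to give rac-2-[3-(2-cyano-6-methoxyphenoxy)phenyl]-3-[3-(4-cyanophenoxy)-4-methoxyphenyl]propanoic acid F3. Coupling with 1-hydroxypyridine-2(1H)-thione (DCC, CH2Cl2, dark) gives the Barton ester 2-thioxopyridin-1(2H)-yl 2-[3-(2-cyano-6-methoxyphenoxy)phenyl]-3-[3-(4-cyanophenoxy)-4-methoxyphenyl]propanoate F4. Visible-light irradiation with tBuSH (Barton reductive decarboxylation; the secondary benzylic radical takes H from the thiol) comes back to the route at 10, bypassing 9 and step 5.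

Step 7 (McMurry macrocyclisation; oligomers or pinacol-type diols possible). The fallback sets out from 12. Double Wittig methylenation with Ph3P=CH2 (from Ph3PCH3Br, KOtBu, THF, 0 °C) gives the distyrene 1-ethenyl-2-[3-[2-[3-(4-ethenylphenoxy)-4-methoxyphenyl]ethyl]phenoxy]-3-methoxybenzene F5. Ring-closing metathesis with the second-generation Grubbs catalyst (H2IMes)(PCy3)Cl2Ru=CHPh in dilute (about 1 mM) refluxing CH2Cl2 closes the same stilbene bridge and comes back to the route at 13 (E or Z, both hydrogenated in step 8).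

**Further compounds**
F1 | step 2 | 2-[3-(2-formyl-6-methoxyphenoxy)phenyl]acetic acid | COc1cccc(C=O)c1Oc1cccc(CC(=O)O)c1
F2 | step 2 | 2-[3-[2-[(E)-(hydroxyimino)methyl]-6-methoxyphenoxy]phenyl]acetic acid | COc1cccc(/C=N/O)c1Oc1cccc(CC(=O)O)c1
F3 | step 4 | rac-2-[3-(2-cyano-6-methoxyphenoxy)phenyl]-3-[3-(4-cyanophenoxy)-4-methoxyphenyl]propanoic acid (racemate, no configuration assigned) | N#Cc1cccc(OC)c1Oc1cccc(c1)C(Cc1ccc(OC)c(Oc2ccc(C#N)cc2)c1)C(=O)O
F4 | step 4 | 2-thioxopyridin-1(2H)-yl 2-[3-(2-cyano-6-methoxyphenoxy)phenyl]-3-[3-(4-cyanophenoxy)-4-methoxyphenyl]propanoate (racemate) | N#Cc1cccc(OC)c1Oc1cccc(c1)C(Cc1ccc(OC)c(Oc2ccc(C#N)cc2)c1)C(=O)ON1C=CC=CC1=S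
F5 | step 7 | 1-ethenyl-2-[3-[2-[3-(4-ethenylphenoxy)-4-methoxyphenyl]ethyl]phenoxy]-3-methoxybenzene | C=Cc1cccc(OC)c1Oc1cccc(CCc2ccc(OC)c(Oc3ccc(C=C)cc3)c2)c1
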